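The two CH2–aryl bonds joining the C6 and C8 methylenes of ring A to the outer phenol rings are disconnected with ring A as the electrophile. In the O7-unmethylated series, the C8 methylene lies ortho to O7–H and the C6 methylene ortho to both O5–H and O7–H, so each can be unmasked as a ring-A ortho-quinone methide. The key step forms both bonds in one operation by boron-to-carbon transfer of a 2-(benzyloxy)phenyl group onto these methides. Its precursor is (2S)-6,8-bis[(dimethylamino)methyl]pinocembrin with free 5- and 7-hydroxyls. O7 is methylated only afterwards, since a 7-methoxy group would leave C8 without an ortho hydroxyl.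

Key step: step 2

Assumption: natural (2S)-pinocembrin is bought as the single enantiomer. C2 is never created in the route, only carried through, so its enantiomeric purity should be checked by chiral HPLC at the start and again after steps 1 and 2.

Remark: the order in which C6 and C8 react in steps 1 and 2 is not known and does not change the outcome. The transient compounds are drawn for one order.

Step 1
Reactants: 1 (2S)-pinocembrin; 2 N,N,N',N'-tetramethylmethanediamine
Product: 4 (2S)-6,8-bis[(dimethylamino)methyl]pinocembrin, via 6-mono-Mannich base 3 (not isolated)
Conditions: 2 (2.5 equiv), 1,4-dioxane, 60 °C; evaporate, triturate with Et2O (no silica), use fresh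
Reagents that add atoms: N,N,N',N'-tetramethylmethanediamine 2, CN(C)CN(C)C
Why: Aromatic Mannich aminomethylation with an aminal as a neutral iminium source: the phloroglucinol-type ring A is strongly nucleophilic at C6 and C8, each ortho to a hydroxyl that protonates the aminal and delivers CH2=NMe2+, so both positions should be aminomethylated without added acid or hydroxide, while C2 is not involved and keeps its (S) configuration.

Step 2
Reactants: 4 (2S)-6,8-bis[(dimethylamino)methyl]pinocembrin; 5 2-(benzyloxy)phenylboronic acid
Product: 9 (2S)-6,8-bis[2-(benzyloxy)benzyl]pinocembrin, via C8-methylene quinone methide 6 (not isolated), via mono-arylated Mannich base 7 (not isolated), via C6-methylene quinone methide 8 (not isolated)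
Conditions: 5 (4 equiv), 1,4-dioxane, 90–100 °C, N2 sweep; aq. NH4Cl work-up
Reagents that add atoms: 2-(benzyloxy)phenylboronic acid 5, OB(O)c1ccccc1OCc1ccccc1
Why: On heating, the zwitterionic Mannich base 4 (7-phenolate/ammonium) should expel dimethylamine to give the ring-A ortho-quinone methide 6 (C7=O, exocyclic C8=CH2), whose oxygen binds boronic acid 5 as a tetracoordinate boronate; the 2-(benzyloxy)phenyl group then migrates from boron to the exocyclic CH2 through a six-membered transition state, restoring aromatic ring A in 7, and the same sequence at C6 (via 8, through O7 or O5) gives 9. The closest known reaction type is the metal-free Petasis-type 1,4-addition of arylboronic acids to ortho-quinone methides released from phenolic Mannich bases, here run twice on one ring. No ring is closed and no stereocentre is created; C2 (S) is a spectator. The selectivity needed is carbon over heteroatom capture of the methide: adducts with amine, phenol or water can re-ionise to the methide, whereas aryl transfer within the boronate is intramolecular and irreversible, so material should funnel to the C–C product, and ipso transfer fixes the ortho relationship between the new CH2 and the benzyloxy group. The excess boronic acid binds released dimethylamine as an amine–boron adduct and the rest leaves with the gas stream, so the medium stays non-basic, ring C does not open by retro-oxa-Michael reaction and C2 should not racemise. The benzyl ethers keep the outer oxygens from acting as nucleophiles and make the later O7 methylation unambiguous.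

Step 3
Reactants: 9 (2S)-6,8-bis[2-(benzyloxy)benzyl]pinocembrin
Product: 10 (2S)-6,8-bis[2-(benzyloxy)benzyl]-5-hydroxy-7-methoxyflavanone
Conditions: TMSCHN2 (2 M in hexanes, 1.5–2 equiv), toluene/MeOH (1:1), 0 °C to rt; AcOH quench
Reagents that add atoms: trimethylsilyldiazomethane, C[Si](C)(C)C=[N+]=[N-]
Why: Diazoalkane O-methylation of an acidic phenol: O7–H, para to the C4 carbonyl, is acidic enough to protonate the diazo carbon in methanol, whereas O5–H is held in a hydrogen bond to C4=O and the outer oxygens are benzylated, so only O7 should be methylated under base-free conditions that cannot open ring C.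

Step 4
Reactants: 10 (2S)-6,8-bis[2-(benzyloxy)benzyl]-5-hydroxy-7-methoxyflavanone
Product: 11 7-methoxydichamanetin
Conditions: H2 (1 atm), 10% Pd/C, EtOAc, rt
Reagents that add atoms: none
Why: Catalytic hydrogenolysis of aryl benzyl ethers over Pd/C, which at 1 atm and room temperature in a neutral solvent should cleave the two O–CH2Ph bonds well before the cyclic O1–C2 ether, the hydrogen-bonded C4 ketone or the diarylmethane links are touched, leaving C2 (S) intact.

Compound list
1 | (2S)-pinocembrin, (2S)-5,7-dihydroxy-2-phenylchroman-4-one | Oc1cc(O)c2c(c1)O[C@H](c1ccccc1)CC2=O | starting material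
2 | N,N,N',N'-tetramethylmethanediamine (bis(dimethylamino)methane) | CN(C)CN(C)C | starting material
3 | (2S)-6-[(dimethylamino)methyl]pinocembrin (mono-Mannich base; the 8-isomer, if formed first, converges on 4) | Oc1c(CN(C)C)c(O)c2c(c1)O[C@H](c1ccccc1)CC2=O | intermediate
4 | (2S)-6,8-bis[(dimethylamino)methyl]-5,7-dihydroxy-2-phenylchroman-4-one | Oc1c(CN(C)C)c(O)c2c(c1CN(C)C)O[C@H](c1ccccc1)CC2=O | intermediate
5 | 2-(benzyloxy)phenylboronic acid | OB(O)c1ccccc1OCc1ccccc1 | starting material
6 | ring-A ortho-quinone methide of 4: C7 oxo, exocyclic CH2 on C8, C6 still bearing CH2NMe2, (2S) | O=C1C(CN(C)C)=C(O)C2=C(C1=C)O[C@H](c1ccccc1)CC2=O | intermediate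
7 | (2S)-8-[2-(benzyloxy)benzyl]-6-[(dimethylamino)methyl]pinocembrin | Oc1c(CN(C)C)c(O)c2c(c1Cc1ccccc1OCc1ccccc1)O[C@H](c1ccccc1)CC2=O | intermediate
8 | ring-A ortho-quinone methide of 7: C7 oxo, exocyclic CH2 on C6, C8 bearing 2-(benzyloxy)benzyl, (2S) | O=C1C(=C)C(O)=C2C(=C1Cc1ccccc1OCc1ccccc1)O[C@H](c1ccccc1)CC2=O | intermediate
9 | (2S)-6,8-bis[2-(benzyloxy)benzyl]-5,7-dihydroxy-2-phenylchroman-4-one | Oc1c(Cc2ccccc2OCc2ccccc2)c(O)c2c(c1Cc1ccccc1OCc1ccccc1)O[C@H](c1ccccc1)CC2=O | intermediate
10 | (2S)-6,8-bis[2-(benzyloxy)benzyl]-5-hydroxy-7-methoxy-2-phenylchroman-4-one | COc1c(Cc2ccccc2OCc2ccccc2)c(O)c2c(c1Cc1ccccc1OCc1ccccc1)O[C@H](c1ccccc1)CC2=O | intermediate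
11 | 7-methoxydichamanetin, (2S)-5-hydroxy-6,8-bis(2-hydroxybenzyl)-7-methoxy-2-phenylchroman-4-one | COc1c(Cc2ccccc2O)c(O)c2c(c1Cc1ccccc1O)O[C@H](c1ccccc1)CC2=O | target

Total steps: 4. Longest linear sequence: 4 steps (1 to 4 to 9 to 10 to 11).

Steps most likely to fail

Step 2. The aryl migration may lose to bimolecular capture of the quinone methide by other flavanone molecules (methylene-bridged oligomers), the sequence may stall after one transfer, or the electron-rich boronic acid may protodeboronate on heating. The fallback reverses the polarity and uses known chemistry, setting out from 1. Heating 1 with 2-hydroxybenzyl alcohol (about 3 equiv) and anhydrous ZnCl2 in 1,4-dioxane at reflux should give (2S)-dichamanetin F1 by Friedel–Crafts ortho-hydroxybenzylation of ring A at C6 and C8. F1 is then treated with TMSCHN2 (about 1.05 equiv) in toluene/MeOH at 0 °C. The most acidic hydroxyl, O7–H, should react first, ahead of the chelated O5–H and the weakly acidic outer phenols, and the sequence returns to the route at 11.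

Step 1. The basic aminal and the released dimethylamine may open ring C to the 2'-hydroxychalcone and reclose it, eroding the configuration at C2, or the reaction may stop after one aminomethylation. The fallback keeps nitrogen protonated throughout and sets out from 1. Treating 1 with preformed N,N-dimethylmethyleneiminium iodide (Eschenmoser's salt, 2.2 equiv) in MeCN at 0 °C to rt should give the bis(hydriodide) of the Mannich base, (2S)-6,8-bis[(dimethylammonio)methyl]pinocembrin diiodide F2, by electrophilic substitution with no free amine present. Brief neutralisation with cold aqueous NaHCO3 and extraction returns to the route at 4.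

Step 4. Over-reduction may compete with O-debenzylation, either as hydrogenolytic opening of the O1–C2 benzylic bond to a dihydrochalcone or as reduction at C4. The fallback is non-reductive and sets out from 10. BCl3 (about 5 equiv) with pentamethylbenzene (about 6 equiv) in CH2Cl2 at −78 °C, followed by a MeOH quench, should cleave both aryl benzyl ethers by Lewis-acid heterolysis with capture of the benzyl cation, which cannot affect O1–C2 or C4=O. It returns to the route at 11, and no new compound lies on the way (F0).

Further compounds
F1 | step 2 | (2S)-dichamanetin, (2S)-5,7-dihydroxy-6,8-bis(2-hydroxybenzyl)-2-phenylchroman-4-one | Oc1c(Cc2ccccc2O)c(O)c2c(c1Cc1ccccc1O)O[C@H](c1ccccc1)CC2=O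
F2 | step 1 | (2S)-6,8-bis[(dimethylammonio)methyl]pinocembrin diiodide | Oc1c(C[NH+](C)C)c(O)c2c(c1C[NH+](C)C)O[C@H](c1ccccc1)CC2=O.[I-].[I-]
F0 | step 4 | none | none
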